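At early times Qe falls apart slowly into two Lx, each Lx turns a Ky into one Wu, and Wu is the chain carrier. On Aj it gives Qa and Kj, and Kj on Ky gives Zo and Wu back. On Gy it gives Dw and Ek, which pairs off to Ym, and the chain ends.

Ky 0.10 M; Aj 1.80 equiv; Gy 0.0100 M; Qe 1 mol%; time 40 min

1. how much Qa there is at 40 min, in percent of the Ky charged
2. the change that raises the amount of Qa at 40 min, in percent of the Ky charged most ("none" if none brings more than 2 percentage points) (blue / red / ochre / none)
3. amount of Qa at 40 min, in percent of the Ky charged, after red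

- blue: doubling the amount of Aj, all else as stated
- red: doubling the dissolution coefficient of step 3, all else as stated
- ochre: doubling the solubility in step 3, all else as stated

- percent here means Ky units held: one Ez counts as two
- what is said of Zo includes Uj
- a doubled species enters its step squared and goes two at a time
- Uj is a solid; its amount is given per volume of the solution
- run time (flask): 40 min

    Gy + Wu → Dw + Ek (k1 = 18000 M⁻¹ s⁻¹)
    Qe → 2 Lx (k2 = 0.0206 min⁻¹)
    Uj ⇌ Zo, rate k3*(cs3 - [Zo]) while solid is left; crystals form when [Zo] > cs3 (cs3 = 0.076 M, k3 = 1.75 min⁻¹)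
    Ky + Lx → Uv + Wu (k4 = 76900 M⁻¹ s⁻¹)
    Ky + Kj → Zo + Wu (k5 = 1.44 × 10⁵ M⁻¹ min⁻¹)
    2 Wu → Ez (k6 = 1.4 × 10⁷ M⁻¹ s⁻¹)
    Aj + Wu → Qa + Kj (k7 = 23500 M⁻¹ s⁻¹)
    2 Ek → Ym (k8 = 3.7 × 10⁶ M⁻¹ s⁻¹)

I carry ν, the turns a Wu makes on Aj for each death on Gy. In the flask it starts at 23.5, and this chain length, the rate of Wu on Aj over its rate on Gy, times the Wu started, gives Qa.

Wu stands near 3.81 × 10⁻⁹ M, its starting supply over its loss on Gy. Each Wu dies on Gy at 180 s⁻¹, far faster than on another Wu at 0.107 s⁻¹, so I let each Wu cost one Gy.

By 40 min the flask has started 0.00112 M of Wu, which gives a first answer of 26.4%. I put that back in. Aj ends near 0.154 M and Gy near 0.00888 M, so ν ends at 22.6. The mean, 23.0, gives 25.9%.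

The dilute neighbour, with 0.060 M of Ky, looks nearly the same, with equal equivalents and loading and so equal Wu per Ky. But its Gy stays at 0.0100 M while its Aj shrinks, so its ν starts lower, at 14.1. The same two rounds give 15.7% for that flask.

Blue doubles ν at the start, and the two rounds give 51.7%. Zo comes one per Qa, so in the flask it reaches 0.0259 M, below the solubility of 0.076 M. It feeds no other step, so I keep 25.9% after red and ochre, and I choose blue.

The forecast says 25.9%, blue and 25.9%, holding that “Each radical therefore kills one Gy”.

The simulation gives 25.9%, blue with a gain of 26 percentage points, and 25.9% after red.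

In the flask Qe feeds the chain throughout, falling to 43.9% by 40.0 min, while Qa climbs from 3.70% at 4.00 min to 25.9%. Meanwhile Zo rises to 0.0259 M with no Uj formed, 0 M. From the readings at 40.0 min, ν has gone from 23.5 to 22.7, and Qa over Dw reads 23.1. In the dilute neighbour, Qa over Dw reads 14.0, and Qa stands at 15.7%.

The rate constants come from no measurement; what happens was integrated by code.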